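**Retrosynthetic overview**
- Locants: ring B = C1 (CHCH3), C2 (CHOAc), C3 (CH2), C4 (CH with the side chain). Ring A = C4a, C5, C6 (bears C19H2OAc), C7, C8 (OH), C8a. Side chain = C11 (CHCH3), C12, C13, C14=C15.
- Endgame: C13–C14 is made by B-alkyl Suzuki coupling on a C12=C13 vinyl group. C1 and C2, cis to each other and to the C4 branch, come from dynamic-kinetic transfer hydrogenation of a 1-methyl-2-tetralone.
- Key disconnection: C4–C11 (enamine of propanal plus the β-carbon of a nitrostyrene) and, in the same flask, C2–C3 (nitroaldol), which closes ring B. The nitro group is removed afterwards.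
- Enabling feature: the ring B methylene C3 lies between benzylic C4 and carbinol C2. One nitro group on C3 first makes C4 electrophilic and then makes C3 nucleophilic toward a C2 aldehyde, and the C4/C11 pair has the syn pattern of the enamine–nitroalkene addition.
- Precursor: an aromatic Claisen rearrangement of the crotyl ether of dimethyl 5-hydroxyisophthalate places C1/C2 on C8a and differentiates the two esters (C4 and C19). Ring order: A (bought), then B (step 9).

Key step: step 9

Remark: commercial crotyl bromide (mainly E) serves because its geometry is lost in step 2; centres left open in a SMILES are racemic or epimeric mixtures, which is harmless because C2 and C3 are flattened in steps 10 and 12 and C1 is set in step 13.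

**Step 1**
Reactants: 1 dimethyl 5-hydroxyisophthalate; 2 (E)-1-bromobut-2-ene (crotyl bromide)
Product: 3 dimethyl 5-[(E)-but-2-enyloxy]isophthalate
Conditions: K2CO3, acetone, reflux
Reagents that add atoms: none
Why: Williamson etherification, in which the phenoxide displaces the primary allylic bromide by SN2 and the esters are inert to carbonate.

**Step 2**
Reactants: 3 dimethyl 5-[(E)-but-2-enyloxy]isophthalate
Product: 4 dimethyl 4-(but-3-en-2-yl)-5-hydroxyisophthalate (racemic)
Conditions: PhNEt2, 200 °C
Reagents that add atoms: none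
Why: Aromatic Claisen rearrangement, whose [3,3] shift brings the crotyl γ-carbon (future C1 with its methyl group) onto an ortho carbon; the two ortho positions are equivalent by symmetry, so one regioisomer should form, and the racemic benzylic centre is reset in step 13.

**Step 3**
Reactants: 4 dimethyl 4-(but-3-en-2-yl)-5-hydroxyisophthalate
Product: 5 dimethyl 4-(but-3-en-2-yl)-5-(triisopropylsilyloxy)isophthalate (racemic)
Conditions: iPr3SiOTf, 2,6-lutidine, CH2Cl2, 0 °C to rt
Reagents that add atoms: triisopropylsilyl triflate CC(C)[Si](C(C)C)(C(C)C)OS(=O)(=O)C(F)(F)F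
Why: Silyl ether formation with the reactive triflate, which copes with the flanked phenol and gives an aryl ether robust enough for hydride, ylide and aqueous carbonate.

**Step 4**
Reactants: 5 dimethyl 4-(but-3-en-2-yl)-5-(triisopropylsilyloxy)isophthalate
Product: 6 [4-(but-3-en-2-yl)-5-(triisopropylsilyloxy)benzene-1,3-diyl]dimethanol (racemic)
Conditions: LiAlH4, THF, 0 °C
Reagents that add atoms: none
Why: Hydride reduction of both esters to benzylic alcohols, with the isolated alkene and the aryl silyl ether untouched.

**Step 5**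
Reactants: 6 [4-(but-3-en-2-yl)-5-(triisopropylsilyloxy)benzene-1,3-diyl]dimethanol
Product: 7 4-(but-3-en-2-yl)-3-(hydroxymethyl)-5-(triisopropylsilyloxy)benzyl acetate (racemic)
Conditions: vinyl acetate, immobilised Candida antarctica lipase B, tBuOMe, rt
Reagents that add atoms: vinyl acetate CC(=O)OC=C
Why: Lipase-catalysed irreversible transesterification, which should acylate only the unflanked C19 alcohol because the other CH2OH sits next to the branched C8a substituent, and which installs a final acetate early.

**Step 6**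
Reactants: 7 4-(but-3-en-2-yl)-3-(hydroxymethyl)-5-(triisopropylsilyloxy)benzyl acetate
Product: 8 4-(but-3-en-2-yl)-3-formyl-5-(triisopropylsilyloxy)benzyl acetate (racemic)
Conditions: activated MnO2, CH2Cl2, rt
Reagents that add atoms: none
Why: Selective oxidation of a benzylic alcohol on MnO2, which leaves acetate, silyl ether and alkene alone and stops at the aldehyde (future C4).

**Step 7**
Reactants: 8 4-(but-3-en-2-yl)-3-formyl-5-(triisopropylsilyloxy)benzyl acetate
Product: 9 4-(but-3-en-2-yl)-3-[(E)-2-nitrovinyl]-5-(triisopropylsilyloxy)benzyl acetate (racemic)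
Conditions: MeNO2 (solvent), NH4OAc (cat.), 90 °C
Reagents that add atoms: nitromethane C[N+](=O)[O-]
Why: Henry reaction with in situ dehydration (nitroaldol condensation), which brings in C3 and gives the conjugated (E)-nitroalkene as the thermodynamic isomer.

**Step 8**
Reactants: 9 4-(but-3-en-2-yl)-3-[(E)-2-nitrovinyl]-5-(triisopropylsilyloxy)benzyl acetate
Product: 11 3-[(E)-2-nitrovinyl]-4-(1-oxopropan-2-yl)-5-(triisopropylsilyloxy)benzyl acetate (racemic), via secondary ozonide 10 (not isolated)
Conditions: O3, CH2Cl2, −78 °C, stopped at consumption of 9; then Me2S, −78 °C to rt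
Reagents that add atoms: ozone [O-][O+]=O
Why: Ozonolysis, in which electrophilic ozone attacks the electron-rich monosubstituted alkene far faster than the electron-poor nitroalkene, and Me2S reduces the ozonide without adding to the nitroalkene.

**Step 9**
Reactants: 11 3-[(E)-2-nitrovinyl]-4-(1-oxopropan-2-yl)-5-(triisopropylsilyloxy)benzyl acetate; 12 propanal
Product: 14 ring B nitro alcohol (4S,11R; mixture at C1/C2/C3), via open-chain Michael adduct 13 (not isolated)
Conditions: 12 (3 equiv), (S)-2-[diphenyl(trimethylsilyloxy)methyl]pyrrolidine (10 mol %), 4-nitrophenol (10 mol %), toluene, 0 °C; then Et3N (0.3 equiv), 0 °C to rt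
Reagents that add atoms: none
Why: The pyrrolidine catalyst condenses only with unbranched 12 to an (E)-enamine whose face away from the CPh2(OSiMe3) group adds through a synclinal open transition state to the β-carbon C4 of the (E)-nitroalkene, which forms the C4–C11 bond and, after hydrolysis, releases 13 and the catalyst. Et3N then converts the C3H2NO2 group into its nitronate, which attacks the tethered C2 aldehyde and closes ring B in a 6-(enolexo)-exo-trig nitroaldol (Henry) reaction. The closest known reaction types are the diarylprolinol silyl ether catalysed aldehyde–nitroalkene Michael addition and the organocatalytic domino Michael/Henry carbocyclisation. C11 (R at this stage) and C4 (S) are fixed by the catalyst, the syn relationship following from the (E)-enamine/(E)-nitroalkene pairing, whereas C1, C2 and C3 arise as mixtures of no consequence, since C2 and C3 are flattened in steps 10 and 12 and C1 is reset in step 13. Chemoselectivity is needed between two aldehydes and several carbon acids: the α-branched, ortho-flanked aldehyde of 11 should not form a reactive enamine with the hindered catalyst, and the nitronate can reach only the C2 aldehyde through a six-membered ring because attack on C12 would give a cyclobutane. The nitro group on C3 is thus the single temporary activator of both bond formations.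

**Step 10**
Reactants: 14 ring B nitro alcohol
Product: 15 α-nitro ketone aldehyde (4S,11R; mixture at C1/C3)
Conditions: Dess–Martin periodinane, CH2Cl2, 0 °C to rt
Reagents that add atoms: none
Why: Dess–Martin oxidation of the secondary β-nitro alcohol under neutral conditions, which merges all C2 epimers, cannot trigger a retro-Henry reaction and leaves the C12 aldehyde and C11 unchanged.

**Step 11**
Reactants: 15 α-nitro ketone aldehyde
Product: 18 α-nitro ketone bearing the C12=C13 vinyl group (4S,11S; mixture at C1/C3), via potassium nitronate aldehyde 16 (not isolated), via potassium nitronate alkene 17 (not isolated)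
Conditions: KN(SiMe3)2 (1.0 equiv), THF, −78 °C; then Ph3P=CH2 [from MePPh3Br and KN(SiMe3)2, 1.3 equiv], −78 to 0 °C; AcOH quench
Reagents that add atoms: methyltriphenylphosphonium bromide C[P+](c1ccccc1)(c1ccccc1)c1ccccc1.[Br-]; KN(SiMe3)2 (potassium kept only in 16 and 17) C[Si](C)(C)[N-][Si](C)(C)C.[K+]
Why: Wittig methylenation, in which the strongly acidic α-nitro ketone is first stored as its delocalised nitronate that masks C2 and C3, so that the ylide meets only the C12 aldehyde at low temperature, faster than C11 can enolise, and the acetic acid quench returns the nitro ketone.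

**Step 12**
Reactants: 18 α-nitro ketone bearing the vinyl group
Product: 19 1-methyl-2-tetralone (4S,11S; both C1 epimers)
Conditions: Bu3SnH, AIBN, toluene, 90 °C
Reagents that add atoms: none
Why: Tin hydride radical denitration, reliable for α-nitro ketones: the stannyl radical adds to a nitro oxygen, loss of Bu3SnONO leaves the carbonyl-stabilised C3 radical, and hydrogen transfer gives the C3 methylene, while cyclisation onto the vinyl group would need a 4-exo or 5-endo mode and should not compete.

**Step 13**
Reactants: 19 1-methyl-2-tetralone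
Product: 20 cis-alcohol (1R,2S,4S,11S)
Conditions: RuCl(p-cymene)[(S,S)-TsDPEN] (2 mol %), HCO2H/Et3N 5:2, CH2Cl2, 30 °C
Reagents that add atoms: none
Why: Noyori–Ikariya asymmetric transfer hydrogenation under dynamic kinetic resolution, a reaction type with close precedent on 1-substituted 2-tetralones: benzylic C1 epimerises rapidly in the medium, and the fastest channel should be hydride delivery to the Re face of C2 in the epimer whose methyl group lies on the side of the C4 branch, since only there is the attacked face free of both substituents and matched to the (S,S) catalyst, which sets C1 (R) and C2 (S) cis to each other and to the C4 branch.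

**Step 14**
Reactants: 20 cis-alcohol
Product: 21 diacetate (1R,2S,4S,11S) with the vinyl group
Conditions: Ac2O, pyridine, DMAP (cat.), CH2Cl2, 0 °C to rt
Reagents that add atoms: acetic anhydride CC(=O)OC(C)=O
Why: DMAP-catalysed acylation of the secondary alcohol with retention at C2, as no bond to a stereocentre is broken.

**Step 15**
Reactants: 21 diacetate with the vinyl group; 22 1-bromo-2-methylprop-1-ene
Product: 24 triisopropylsilyl ether of the target (1R,2S,4S,11S), via B-alkyl-9-BBN borane 23 (not isolated)
Conditions: 9-BBN-H, THF, rt; then 22, PdCl2(dppf) (5 mol %), AsPh3, Cs2CO3, DMF/H2O, rt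
Reagents that add atoms: 9-BBN-H (boron and ring carbons kept only in 23) B1C2CCCC1CCC2
Why: Anti-Markovnikov hydroboration of the monosubstituted alkene followed by B-alkyl Suzuki–Miyaura coupling with the alkenyl bromide, which builds C13–C14 and the trisubstituted alkene at room temperature under conditions known to spare acetates, and touches no stereocentre.

**Step 16**
Reactants: 24 triisopropylsilyl ether of the target
Product: 25 target (1R,2S,4S,11S)-2,19-diacetoxy-8-hydroxyserrulat-14-ene
Conditions: Bu4NF, AcOH (1:1), THF, 0 °C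
Reagents that add atoms: none
Why: Fluoride-induced cleavage of the aryl silyl ether, with the acetic acid buffer protonating the phenoxide at once so that neither acetate should migrate or be cleaved.

**Compound list**
1 | dimethyl 5-hydroxyisophthalate | COC(=O)c1cc(O)cc(c1)C(=O)OC | starting material
2 | (E)-1-bromobut-2-ene (crotyl bromide) | C/C=C/CBr | starting material
3 | dimethyl 5-[(E)-but-2-enyloxy]isophthalate | COC(=O)c1cc(OC/C=C/C)cc(c1)C(=O)OC | intermediate
4 | dimethyl 4-(but-3-en-2-yl)-5-hydroxyisophthalate, racemic | COC(=O)c1cc(O)c(C(C)C=C)c(c1)C(=O)OC | intermediate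
5 | dimethyl 4-(but-3-en-2-yl)-5-(triisopropylsilyloxy)isophthalate, racemic | COC(=O)c1cc(O[Si](C(C)C)(C(C)C)C(C)C)c(C(C)C=C)c(c1)C(=O)OC | intermediate
6 | [4-(but-3-en-2-yl)-5-(triisopropylsilyloxy)benzene-1,3-diyl]dimethanol, racemic | OCc1cc(O[Si](C(C)C)(C(C)C)C(C)C)c(C(C)C=C)c(CO)c1 | intermediate
7 | 4-(but-3-en-2-yl)-3-(hydroxymethyl)-5-(triisopropylsilyloxy)benzyl acetate, racemic | CC(=O)OCc1cc(O[Si](C(C)C)(C(C)C)C(C)C)c(C(C)C=C)c(CO)c1 | intermediate
8 | 4-(but-3-en-2-yl)-3-formyl-5-(triisopropylsilyloxy)benzyl acetate, racemic | CC(=O)OCc1cc(O[Si](C(C)C)(C(C)C)C(C)C)c(C(C)C=C)c(C=O)c1 | intermediate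
9 | 4-(but-3-en-2-yl)-3-[(E)-2-nitrovinyl]-5-(triisopropylsilyloxy)benzyl acetate, racemic | CC(=O)OCc1cc(O[Si](C(C)C)(C(C)C)C(C)C)c(C(C)C=C)c(/C=C/[N+](=O)[O-])c1 | intermediate
10 | secondary ozonide (1,2,4-trioxolane) of the vinyl group of 9 | CC(=O)OCc1cc(O[Si](C(C)C)(C(C)C)C(C)C)c(C(C)C2OCOO2)c(/C=C/[N+](=O)[O-])c1 | intermediate
11 | 3-[(E)-2-nitrovinyl]-4-(1-oxopropan-2-yl)-5-(triisopropylsilyloxy)benzyl acetate, racemic | CC(=O)OCc1cc(O[Si](C(C)C)(C(C)C)C(C)C)c(C(C)C=O)c(/C=C/[N+](=O)[O-])c1 | intermediate
12 | propanal | CCC=O | starting material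
13 | 3-[(2S,3R)-3-methyl-1-nitro-4-oxobutan-2-yl]-4-(1-oxopropan-2-yl)-5-(triisopropylsilyloxy)benzyl acetate, both C1 epimers | CC(=O)OCc1cc(O[Si](C(C)C)(C(C)C)C(C)C)c(C(C)C=O)c(c1)[C@H]([C@@H](C)C=O)C[N+](=O)[O-] | intermediate
14 | tetralin with C1 methyl, C2 hydroxyl, C3 nitro, (4S)-[(R)-1-oxopropan-2-yl], C6 acetoxymethyl, C8 triisopropylsilyloxy; mixture at C1, C2, C3 | CC(=O)OCc1cc(O[Si](C(C)C)(C(C)C)C(C)C)c2c(c1)[C@H]([C@@H](C)C=O)C([N+](=O)[O-])C(O)C2C | intermediate
15 | 2-oxo analogue of 14 (α-nitro ketone aldehyde), 4S,11R; mixture at C1, C3 | CC(=O)OCc1cc(O[Si](C(C)C)(C(C)C)C(C)C)c2c(c1)[C@H]([C@@H](C)C=O)C([N+](=O)[O-])C(=O)C2C | intermediate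
16 | potassium nitronate of 15 | CC(=O)OCc1cc(O[Si](C(C)C)(C(C)C)C(C)C)c2c(c1)[C@H]([C@@H](C)C=O)C(=[N+]([O-])[O-])C(=O)C2C.[K+] | intermediate
17 | potassium nitronate of 18 | CC(=O)OCc1cc(O[Si](C(C)C)(C(C)C)C(C)C)c2c(c1)[C@H]([C@@H](C)C=C)C(=[N+]([O-])[O-])C(=O)C2C.[K+] | intermediate
18 | α-nitro ketone with (4S)-[(S)-but-3-en-2-yl] group; mixture at C1, C3 | CC(=O)OCc1cc(O[Si](C(C)C)(C(C)C)C(C)C)c2c(c1)[C@H]([C@@H](C)C=C)C([N+](=O)[O-])C(=O)C2C | intermediate
19 | (4S)-4-[(S)-but-3-en-2-yl]-1-methyl-2-tetralone with C6 acetoxymethyl and C8 triisopropylsilyloxy; both C1 epimers | CC(=O)OCc1cc(O[Si](C(C)C)(C(C)C)C(C)C)c2c(c1)[C@H]([C@@H](C)C=C)CC(=O)C2C | intermediate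
20 | (1R,2S,4S,11S)-alcohol, all three ring B substituents cis | CC(=O)OCc1cc(O[Si](C(C)C)(C(C)C)C(C)C)c2c(c1)[C@H]([C@@H](C)C=C)C[C@H](O)[C@@H]2C | intermediate
21 | (1R,2S,4S,11S)-2,19-diacetate with the but-3-en-2-yl group | CC(=O)OCc1cc(O[Si](C(C)C)(C(C)C)C(C)C)c2c(c1)[C@H]([C@@H](C)C=C)C[C@H](OC(C)=O)[C@@H]2C | intermediate
22 | 1-bromo-2-methylprop-1-ene | CC(C)=CBr | starting material
23 | B-alkyl-9-BBN borane from 21 (boron on C13) | CC(=O)OCc1cc(O[Si](C(C)C)(C(C)C)C(C)C)c2c(c1)[C@H]([C@@H](C)CCB3C4CCCC3CCC4)C[C@H](OC(C)=O)[C@@H]2C | intermediate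
24 | 8-O-triisopropylsilyl ether of the target, 1R,2S,4S,11S | CC(=O)OCc1cc(O[Si](C(C)C)(C(C)C)C(C)C)c2c(c1)[C@H]([C@@H](C)CCC=C(C)C)C[C@H](OC(C)=O)[C@@H]2C | intermediate
25 | (1R,2S,4S,11S)-2,19-diacetoxy-8-hydroxyserrulat-14-ene | CC(=O)OCc1cc(O)c2c(c1)[C@H]([C@@H](C)CCC=C(C)C)C[C@H](OC(C)=O)[C@@H]2C | target

**Total step count:** 16. **Longest linear sequence:** 16 steps (from 1).

**Steps most likely to fail**

1. **Step 9.** The C12 aldehyde may enolise during the amine-triggered ring closure, with loss of configuration at C11, and aldol pathways between the two free aldehyde groups may intervene. The fallback sets out from 9 and comes back at 15, and it never lets the two aldehydes be free together.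
   - Compound 9, whose C2 is still masked as the vinyl group, undergoes the same catalytic Michael addition with 12 to give the vinyl-masked Michael adduct F1.
   - HC(OMe)3 and pyridinium tosylate in MeOH convert its aldehyde into the dimethyl acetal F2, which locks C11.
   - Ozonolysis with Me2S work-up unmasks C2 in the acetal aldehyde F3.
   - DBU in CH2Cl2 closes ring B to the nitro alcohol acetal F4.
   - Dess–Martin oxidation gives the nitro ketone acetal F5.
   - Aqueous CF3CO2H in CH2Cl2 releases 15.

2. **Step 13.** The reduction may drain the wrong C1 epimer, or facial selectivity at C2 may be poor if catalyst and substrate bias do not cooperate. The fallback sets out from 19 and comes back at 20, and it sets the two centres one after the other under substrate control.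
   - LiN(SiMe3)2 (1.0 equiv, THF, −78 °C) gives the conjugated lithium enolate F7.
   - Kinetic protonation by the bulky 2,6-di-tert-butyl-4-methylphenol from the face opposite the C4 branch gives the (1R)-ketone F8.
   - LiBH(s-Bu)3, added at −78 °C before C1 can equilibrate, attacks the same open face and gives 20.

3. **Step 11.** The nitro ketone may suffer nucleophilic cleavage, or C11 may enolise in the basic medium before olefination. The fallback sets out from 15 and comes back at 19, and it avoids base altogether.
   - Bu3SnH and AIBN in toluene first remove the nitro group to give the keto aldehyde F6.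
   - A gem-dimetallic methylenation (CH2I2, Zn, Ti(OiPr)4, THF, 0 °C), which is non-basic and selective for aldehydes over ketones, then gives 19.

**Further compounds**
F1 | step 9 | 4-(but-3-en-2-yl)-3-[(2S,3R)-3-methyl-1-nitro-4-oxobutan-2-yl]-5-(triisopropylsilyloxy)benzyl acetate, both C1 epimers | CC(=O)OCc1cc(O[Si](C(C)C)(C(C)C)C(C)C)c(C(C)C=C)c(c1)[C@H]([C@@H](C)C=O)C[N+](=O)[O-]
F2 | step 9 | dimethyl acetal of F1 | CC(=O)OCc1cc(O[Si](C(C)C)(C(C)C)C(C)C)c(C(C)C=C)c(c1)[C@H]([C@@H](C)C(OC)OC)C[N+](=O)[O-]
F3 | step 9 | acetal aldehyde (vinyl group of F2 cleaved to the C2 aldehyde) | CC(=O)OCc1cc(O[Si](C(C)C)(C(C)C)C(C)C)c(C(C)C=O)c(c1)[C@H]([C@@H](C)C(OC)OC)C[N+](=O)[O-]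
F4 | step 9 | ring B nitro alcohol with C12 dimethyl acetal, 4S,11R; mixture at C1, C2, C3 | CC(=O)OCc1cc(O[Si](C(C)C)(C(C)C)C(C)C)c2c(c1)[C@H]([C@@H](C)C(OC)OC)C([N+](=O)[O-])C(O)C2C
F5 | step 9 | α-nitro ketone with C12 dimethyl acetal, 4S,11R; mixture at C1, C3 | CC(=O)OCc1cc(O[Si](C(C)C)(C(C)C)C(C)C)c2c(c1)[C@H]([C@@H](C)C(OC)OC)C([N+](=O)[O-])C(=O)C2C
F6 | step 11 | keto aldehyde (2-tetralone with the C12 aldehyde), 4S,11R; both C1 epimers | CC(=O)OCc1cc(O[Si](C(C)C)(C(C)C)C(C)C)c2c(c1)[C@H]([C@@H](C)C=O)CC(=O)C2C
F7 | step 13 | lithium C1=C2 enolate of 19 | CC(=O)OCc1cc(O[Si](C(C)C)(C(C)C)C(C)C)c2c(c1)[C@H]([C@@H](C)C=C)CC([O-])=C2C.[Li+]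
F8 | step 13 | (1R,4S,11S)-ketone, C1 methyl cis to the C4 branch | CC(=O)OCc1cc(O[Si](C(C)C)(C(C)C)C(C)C)c2c(c1)[C@H]([C@@H](C)C=C)CC(=O)[C@@H]2C
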